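The disconnection is the C2–C3 bond of the furan ring (ring B) of the benzofuran. C2 lies between O1 and the guaiacyl ring (ring C) and C3 holds the formyl carbon, so C2 maps onto the CH2 of an aryl benzyl ether and C3 onto the carbene carbon of an aryl diazoacetate. In one operation a dirhodium carbene inserts into that O-benzylic C–H bond, making C2–C3 and closing ring B. The precursor is a methyl 2-diazo-2-arylacetate on ring A whose ortho oxygen carries the 3-methoxy-4-silyloxybenzyl group; the phenol is held as a TIPS ether (more base-stable than TBS) and the side-chain alcohol as a TBS ether.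

Key step: step 11

Remark: ring A is the benzo ring, ring B the furan ring and ring C the pendant 4-hydroxy-3-methoxyphenyl ring; the target has no stereocentre, so 16 is made as a racemate with an achiral catalyst and any trans isomer formed with it is carried on.

Step 1
Reactants: 1 dihydroconiferyl alcohol; 2 allyl bromide
Product: 3 3-[4-(allyloxy)-3-methoxyphenyl]propan-1-ol
Conditions: K2CO3, acetone, reflux
Reagents that add atoms: none
Why: Williamson ether synthesis in which K2CO3 deprotonates only the phenol, far more acidic than the primary alcohol, and the phenoxide displaces bromide from allyl bromide.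

Step 2
Reactants: 3 3-[4-(allyloxy)-3-methoxyphenyl]propan-1-ol
Product: 4 tert-butyl{3-[4-(allyloxy)-3-methoxyphenyl]propoxy}dimethylsilane
Conditions: TBSCl, imidazole, DMF, rt
Reagents that add atoms: tert-butyldimethylsilyl chloride, CC(C)(C)[Si](C)(C)Cl
Why: Imidazole-promoted silylation (Corey protocol) of the only hydroxyl group masks the side-chain alcohol against the later oxidations and the carbene.

Step 3
Reactants: 4 tert-butyl{3-[4-(allyloxy)-3-methoxyphenyl]propoxy}dimethylsilane
Product: 6 2-allyl-6-methoxy-4-[3-(tert-butyldimethylsilyloxy)propyl]phenol, via dienone 5 (not isolated)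
Conditions: PhNEt2, 200 °C, argon
Reagents that add atoms: none
Why: Aromatic Claisen rearrangement, in which the [3,3] shift delivers the allyl group to the only unsubstituted ortho carbon (the future C3a) and dienone 5 tautomerises to the phenol, so its stereocentre is lost.

Step 4
Reactants: 7 vanillin
Product: 8 3-methoxy-4-(triisopropylsilyloxy)benzaldehyde
Conditions: TIPSCl, imidazole, DMF, rt
Reagents that add atoms: triisopropylsilyl chloride, CC(C)[Si](Cl)(C(C)C)C(C)C
Why: Imidazole-promoted silylation of the phenol, the bulky TIPS group being chosen because aryl TIPS ethers tolerate the carbonate, DBU and hydride reagents used later.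

Step 5
Reactants: 8 3-methoxy-4-(triisopropylsilyloxy)benzaldehyde
Product: 9 [3-methoxy-4-(triisopropylsilyloxy)phenyl]methanol
Conditions: NaBH4, MeOH, 0 °C
Reagents that add atoms: none
Why: Borohydride reduction of the aromatic aldehyde to the benzylic alcohol, which at 0 °C should leave the aryl silyl ether untouched.

Step 6
Reactants: 6 2-allyl-6-methoxy-4-[3-(tert-butyldimethylsilyloxy)propyl]phenol; 9 [3-methoxy-4-(triisopropylsilyloxy)phenyl]methanol
Product: 10 1-allyl-3-methoxy-2-{[3-methoxy-4-(triisopropylsilyloxy)benzyl]oxy}-5-[3-(tert-butyldimethylsilyloxy)propyl]benzene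
Conditions: PPh3, DIAD, THF, 0 °C to rt
Reagents that add atoms: none
Why: Mitsunobu etherification, in which the phenol protonates the PPh3–DIAD betaine and its phenoxide displaces the activated primary benzylic oxygen, so that no labile para-silyloxybenzyl halide has to be made.

Step 7
Reactants: 10 1-allyl-3-methoxy-2-{[3-methoxy-4-(triisopropylsilyloxy)benzyl]oxy}-5-[3-(tert-butyldimethylsilyloxy)propyl]benzene
Product: 12 2-{3-methoxy-2-{[3-methoxy-4-(triisopropylsilyloxy)benzyl]oxy}-5-[3-(tert-butyldimethylsilyloxy)propyl]phenyl}acetaldehyde, via diol 11 (not isolated)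
Conditions: OsO4 (cat.), NaIO4, 2,6-lutidine, 1,4-dioxane/H2O 3:1, rt
Reagents that add atoms: osmium tetroxide OsO4, O=[Os](=O)(=O)=O (catalytic oxygen carrier); sodium periodate NaIO4, [Na+].[O-]I(=O)(=O)=O (terminal oxygen source)
Why: Lemieux–Johnson oxidation, in which catalytic OsO4 dihydroxylates the only alkene and NaIO4 cleaves diol 11 and reoxidises osmium, with 2,6-lutidine holding back over-oxidation and the electron-rich arenes and ethers staying inert.

Step 8
Reactants: 12 2-{3-methoxy-2-{[3-methoxy-4-(triisopropylsilyloxy)benzyl]oxy}-5-[3-(tert-butyldimethylsilyloxy)propyl]phenyl}acetaldehyde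
Product: 13 2-{3-methoxy-2-{[3-methoxy-4-(triisopropylsilyloxy)benzyl]oxy}-5-[3-(tert-butyldimethylsilyloxy)propyl]phenyl}acetic acid
Conditions: NaClO2, NaH2PO4, 2-methyl-2-butene, t-BuOH/H2O, 0 °C to rt
Reagents that add atoms: sodium chlorite NaClO2, [Na+].[O-]Cl=O
Why: Pinnick (Lindgren) oxidation converts the crude, enolisable arylacetaldehyde into the acid under buffered conditions while 2-methyl-2-butene traps HOCl before it can chlorinate the electron-rich rings.

Step 9
Reactants: 13 2-{3-methoxy-2-{[3-methoxy-4-(triisopropylsilyloxy)benzyl]oxy}-5-[3-(tert-butyldimethylsilyloxy)propyl]phenyl}acetic acid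
Product: 14 methyl 2-{3-methoxy-2-{[3-methoxy-4-(triisopropylsilyloxy)benzyl]oxy}-5-[3-(tert-butyldimethylsilyloxy)propyl]phenyl}acetate
Conditions: MeI, K2CO3, DMF, rt
Reagents that add atoms: iodomethane, CI
Why: SN2 O-alkylation of the carboxylate with MeI under mild carbonate base, which at room temperature should affect neither silyl ether nor the benzylic ester position.

Step 10
Reactants: 14 methyl 2-{3-methoxy-2-{[3-methoxy-4-(triisopropylsilyloxy)benzyl]oxy}-5-[3-(tert-butyldimethylsilyloxy)propyl]phenyl}acetate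
Product: 15 methyl 2-diazo-2-{3-methoxy-2-{[3-methoxy-4-(triisopropylsilyloxy)benzyl]oxy}-5-[3-(tert-butyldimethylsilyloxy)propyl]phenyl}acetate
Conditions: 4-acetamidobenzenesulfonyl azide (p-ABSA), DBU, MeCN, 0 °C to rt
Reagents that add atoms: 4-acetamidobenzenesulfonyl azide, CC(=O)Nc1ccc(cc1)S(=O)(=O)N=[N+]=[N-]
Why: Regitz diazo transfer, in which DBU deprotonates the benzylic ester α-carbon and the enolate takes the terminal N2 unit from the sulfonyl azide to give the aryl diazoacetate.

Step 11
Reactants: 15 methyl 2-diazo-2-{3-methoxy-2-{[3-methoxy-4-(triisopropylsilyloxy)benzyl]oxy}-5-[3-(tert-butyldimethylsilyloxy)propyl]phenyl}acetate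
Product: 16 methyl cis-7-methoxy-2-[3-methoxy-4-(triisopropylsilyloxy)phenyl]-5-[3-(tert-butyldimethylsilyloxy)propyl]-2,3-dihydrobenzofuran-3-carboxylate (racemic; 2S*,3R*; H-2 and H-3 on the same face)
Conditions: Rh2(OAc)4 (1 mol %), CH2Cl2, rt, slow addition of 15, argon
Reagents that add atoms: none
Why: Rh2(OAc)4 takes up the diazo carbon of 15, N2 leaves, and the resulting donor–acceptor rhodium carbene (aryl donor, ester acceptor) meets a C–H bond of the OCH2 group in a concerted, asynchronous three-centre transition state with hydride-transfer character, so the carbene carbon becomes C3 and the benzylic carbon becomes C2. The closest known reaction type is the dirhodium-catalysed intramolecular 1,5 C–H insertion of ortho-benzyloxy aryl diazoacetates to 2-aryl-2,3-dihydrobenzofuran-3-carboxylates. Ring B closes by C–C bond formation across a five-membered transition state made of the carbene carbon, two ring A carbons, O1 and the benzylic carbon, that is a 1,5-insertion. C2 and C3 are created in the same event and the cis relationship should follow from the kinetically preferred transition-state geometry; the catalyst is achiral, so 16 is racemic, and neither centre matters because step 12 erases both. The step needs site selectivity for the O-benzylic C–H over the methoxy, silyl ether and aromatic positions and over carbene dimerisation; the five-membered geometry, activation of that C–H by O1 and by electron-rich ring C, the tempered reactivity of a donor–acceptor carbene and slow addition of 15 should secure it.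

Step 12
Reactants: 16 methyl cis-7-methoxy-2-[3-methoxy-4-(triisopropylsilyloxy)phenyl]-5-[3-(tert-butyldimethylsilyloxy)propyl]-2,3-dihydrobenzofuran-3-carboxylate
Product: 17 methyl 7-methoxy-2-[3-methoxy-4-(triisopropylsilyloxy)phenyl]-5-[3-(tert-butyldimethylsilyloxy)propyl]benzofuran-3-carboxylate
Conditions: DDQ, anhydrous 1,4-dioxane, 90 °C
Reagents that add atoms: none
Why: DDQ dehydrogenation, in which hydride abstraction from C2 (benzylic and α to O1) gives an oxocarbenium ion that loses H-3, the gain of furan aromaticity driving the reaction and removing both stereocentres.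

Step 13
Reactants: 17 methyl 7-methoxy-2-[3-methoxy-4-(triisopropylsilyloxy)phenyl]-5-[3-(tert-butyldimethylsilyloxy)propyl]benzofuran-3-carboxylate
Product: 18 {7-methoxy-2-[3-methoxy-4-(triisopropylsilyloxy)phenyl]-5-[3-(tert-butyldimethylsilyloxy)propyl]benzofuran-3-yl}methanol
Conditions: i-Bu2AlH (DIBAL), CH2Cl2, −78 to 0 °C; Rochelle salt work-up
Reagents that add atoms: none
Why: DIBAL reduction of the conjugated methyl ester through the aldehyde to the primary alcohol, the silyl ethers and the benzofuran being inert to the hydride at low temperature.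

Step 14
Reactants: 18 {7-methoxy-2-[3-methoxy-4-(triisopropylsilyloxy)phenyl]-5-[3-(tert-butyldimethylsilyloxy)propyl]benzofuran-3-yl}methanol
Product: 19 7-methoxy-2-[3-methoxy-4-(triisopropylsilyloxy)phenyl]-5-[3-(tert-butyldimethylsilyloxy)propyl]benzofuran-3-carbaldehyde
Conditions: activated MnO2, CH2Cl2, rt
Reagents that add atoms: none
Why: MnO2 oxidation of the benzylic-type (benzofuran-3-yl)methanol stops cleanly at the aldehyde.

Step 15
Reactants: 19 7-methoxy-2-[3-methoxy-4-(triisopropylsilyloxy)phenyl]-5-[3-(tert-butyldimethylsilyloxy)propyl]benzofuran-3-carbaldehyde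
Product: 20 2-(4-hydroxy-3-methoxyphenyl)-5-(3-hydroxypropyl)-7-methoxybenzofuran-3-carbaldehyde
Conditions: Bu4NF, AcOH, THF, 0 °C to rt
Reagents that add atoms: none
Why: Fluoride-mediated desilylation driven by Si–F bond formation removes the TBS and TIPS groups in one operation, acetic acid buffering the liberated phenoxide and alkoxide so the aldehyde does not meet strong base.

Compound list
1 | dihydroconiferyl alcohol, 4-(3-hydroxypropyl)-2-methoxyphenol | COc1cc(CCCO)ccc1O | starting material
2 | allyl bromide | C=CCBr | starting material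
3 | 3-[4-(allyloxy)-3-methoxyphenyl]propan-1-ol | COc1cc(CCCO)ccc1OCC=C | intermediate
4 | tert-butyl{3-[4-(allyloxy)-3-methoxyphenyl]propoxy}dimethylsilane | COc1cc(CCCO[Si](C)(C)C(C)(C)C)ccc1OCC=C | intermediate
5 | 6-allyl-2-methoxy-4-[3-(tert-butyldimethylsilyloxy)propyl]cyclohexa-2,4-dien-1-one (racemic; formed in the flask, not isolated) | COC1=CC(CCCO[Si](C)(C)C(C)(C)C)=CC(CC=C)C1=O | intermediate
6 | 2-allyl-6-methoxy-4-[3-(tert-butyldimethylsilyloxy)propyl]phenol | COc1cc(CCCO[Si](C)(C)C(C)(C)C)cc(CC=C)c1O | intermediate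
7 | vanillin | COc1cc(C=O)ccc1O | starting material
8 | 3-methoxy-4-(triisopropylsilyloxy)benzaldehyde | COc1cc(C=O)ccc1O[Si](C(C)C)(C(C)C)C(C)C | intermediate
9 | [3-methoxy-4-(triisopropylsilyloxy)phenyl]methanol | COc1cc(CO)ccc1O[Si](C(C)C)(C(C)C)C(C)C | intermediate
10 | 1-allyl-3-methoxy-2-{[3-methoxy-4-(triisopropylsilyloxy)benzyl]oxy}-5-[3-(tert-butyldimethylsilyloxy)propyl]benzene | COc1cc(CCCO[Si](C)(C)C(C)(C)C)cc(CC=C)c1OCc1ccc(O[Si](C(C)C)(C(C)C)C(C)C)c(OC)c1 | intermediate
11 | 3-{3-methoxy-2-{[3-methoxy-4-(triisopropylsilyloxy)benzyl]oxy}-5-[3-(tert-butyldimethylsilyloxy)propyl]phenyl}propane-1,2-diol (racemic; formed in the flask, not isolated) | COc1cc(CCCO[Si](C)(C)C(C)(C)C)cc(CC(O)CO)c1OCc1ccc(O[Si](C(C)C)(C(C)C)C(C)C)c(OC)c1 | intermediate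
12 | 2-{3-methoxy-2-{[3-methoxy-4-(triisopropylsilyloxy)benzyl]oxy}-5-[3-(tert-butyldimethylsilyloxy)propyl]phenyl}acetaldehyde | COc1cc(CCCO[Si](C)(C)C(C)(C)C)cc(CC=O)c1OCc1ccc(O[Si](C(C)C)(C(C)C)C(C)C)c(OC)c1 | intermediate
13 | 2-{3-methoxy-2-{[3-methoxy-4-(triisopropylsilyloxy)benzyl]oxy}-5-[3-(tert-butyldimethylsilyloxy)propyl]phenyl}acetic acid | COc1cc(CCCO[Si](C)(C)C(C)(C)C)cc(CC(=O)O)c1OCc1ccc(O[Si](C(C)C)(C(C)C)C(C)C)c(OC)c1 | intermediate
14 | methyl 2-{3-methoxy-2-{[3-methoxy-4-(triisopropylsilyloxy)benzyl]oxy}-5-[3-(tert-butyldimethylsilyloxy)propyl]phenyl}acetate | COC(=O)Cc1cc(CCCO[Si](C)(C)C(C)(C)C)cc(OC)c1OCc1ccc(O[Si](C(C)C)(C(C)C)C(C)C)c(OC)c1 | intermediate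
15 | methyl 2-diazo-2-{3-methoxy-2-{[3-methoxy-4-(triisopropylsilyloxy)benzyl]oxy}-5-[3-(tert-butyldimethylsilyloxy)propyl]phenyl}acetate | COC(=O)C(=[N+]=[N-])c1cc(CCCO[Si](C)(C)C(C)(C)C)cc(OC)c1OCc1ccc(O[Si](C(C)C)(C(C)C)C(C)C)c(OC)c1 | intermediate
16 | methyl cis-7-methoxy-2-[3-methoxy-4-(triisopropylsilyloxy)phenyl]-5-[3-(tert-butyldimethylsilyloxy)propyl]-2,3-dihydrobenzofuran-3-carboxylate (racemic, 2S*,3R*; one enantiomer drawn) | COC(=O)[C@H]1[C@@H](c2ccc(O[Si](C(C)C)(C(C)C)C(C)C)c(OC)c2)Oc2c(OC)cc(CCCO[Si](C)(C)C(C)(C)C)cc21 | intermediate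
17 | methyl 7-methoxy-2-[3-methoxy-4-(triisopropylsilyloxy)phenyl]-5-[3-(tert-butyldimethylsilyloxy)propyl]benzofuran-3-carboxylate | COC(=O)c1c(-c2ccc(O[Si](C(C)C)(C(C)C)C(C)C)c(OC)c2)oc2c(OC)cc(CCCO[Si](C)(C)C(C)(C)C)cc12 | intermediate
18 | {7-methoxy-2-[3-methoxy-4-(triisopropylsilyloxy)phenyl]-5-[3-(tert-butyldimethylsilyloxy)propyl]benzofuran-3-yl}methanol | OCc1c(-c2ccc(O[Si](C(C)C)(C(C)C)C(C)C)c(OC)c2)oc2c(OC)cc(CCCO[Si](C)(C)C(C)(C)C)cc12 | intermediate
19 | 7-methoxy-2-[3-methoxy-4-(triisopropylsilyloxy)phenyl]-5-[3-(tert-butyldimethylsilyloxy)propyl]benzofuran-3-carbaldehyde | O=Cc1c(-c2ccc(O[Si](C(C)C)(C(C)C)C(C)C)c(OC)c2)oc2c(OC)cc(CCCO[Si](C)(C)C(C)(C)C)cc12 | intermediate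
20 | 2-(4-hydroxy-3-methoxyphenyl)-5-(3-hydroxypropyl)-7-methoxybenzofuran-3-carbaldehyde (achiral) | COc1cc(-c2oc3c(OC)cc(CCCO)cc3c2C=O)ccc1O | target

Total step count: 15. Longest linear sequence: 13 steps (steps 1–3 and 6–15, from dihydroconiferyl alcohol 1); steps 4 and 5 form the side branch from vanillin 7.

Steps most likely to fail

Step 11. The carbene may dimerise, or hydride transfer from the very electron-rich benzylic position may be followed by fragmentation of the zwitterion instead of C–C bond formation. The fallback sets out from 4 and 8 and comes back to the route at 17 (steps 11 and 12 are then not needed); it builds ring B by a palladium-catalysed carbonylative annulation with the ester carbon delivered by CO. Deallylation of 4 (Pd(PPh3)4, morpholine, THF, rt) should give 2-methoxy-4-[3-(tert-butyldimethylsilyloxy)propyl]phenol F1. Iodination ortho to the hydroxyl group (N-iodosuccinimide, MeCN, 0 °C) should give 2-iodo-6-methoxy-4-[3-(tert-butyldimethylsilyloxy)propyl]phenol F2. Colvin homologation of aldehyde 8 (Me3SiCHN2, LDA, THF, −78 °C to rt) should give (4-ethynyl-2-methoxyphenoxy)triisopropylsilane F3. Sonogashira coupling of F2 with F3 (PdCl2(PPh3)2, CuI, Et3N, THF, rt, kept cool to hold back premature cyclisation) should give 2-methoxy-6-{[3-methoxy-4-(triisopropylsilyloxy)phenyl]ethynyl}-4-[3-(tert-butyldimethylsilyloxy)propyl]phenol F4. Oxidative alkoxycarbonylative cyclisation of F4 (PdI2, thiourea, CBr4, Cs2CO3, CO 1 atm, MeOH, 40 °C) should give 17. If the aryl silyl ether is partly lost in the basic methanol, treatment with TIPSCl and imidazole restores it.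

Step 12. Hydride abstraction at C2 may be sluggish with the silylated phenol, and DDQ may instead attack the ring A benzylic CH2 of the silyloxypropyl chain or over-oxidise. The fallback sets out from 16 and comes back at 17, replacing hydride abstraction by enolate functionalisation and syn-elimination. Deprotonation at C3 (LiHMDS, THF, −78 °C) and trapping with PhSeCl on the face opposite the C2 aryl group should give methyl 7-methoxy-2-[3-methoxy-4-(triisopropylsilyloxy)phenyl]-3-(phenylselanyl)-5-[3-(tert-butyldimethylsilyloxy)propyl]-2,3-dihydrobenzofuran-3-carboxylate F5, in which selenium is syn to H-2. Oxidation (H2O2, pyridine, CH2Cl2, 0 °C) and selenoxide syn-elimination should then give 17.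

Step 6. The activated, electron-rich benzylic alcohol may ionise before the hindered 2,6-disubstituted phenoxide attacks, leading to C-alkylation or self-condensation and incomplete etherification. The fallback sets out from 9 and 6 and comes back at 10, replacing the redox condensation by a plain SN2 alkylation. Appel bromination of 9 (CBr4, PPh3, CH2Cl2, 0 °C) should give 4-(bromomethyl)-2-methoxy-1-(triisopropylsilyloxy)benzene F6, used at once. Alkylation of phenol 6 with it (K2CO3, Bu4NI cat., acetone, reflux) should give 10.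

Further compounds
F1 | step 11 | 2-methoxy-4-[3-(tert-butyldimethylsilyloxy)propyl]phenol | COc1cc(CCCO[Si](C)(C)C(C)(C)C)ccc1O
F2 | step 11 | 2-iodo-6-methoxy-4-[3-(tert-butyldimethylsilyloxy)propyl]phenol | COc1cc(CCCO[Si](C)(C)C(C)(C)C)cc(I)c1O
F3 | step 11 | (4-ethynyl-2-methoxyphenoxy)triisopropylsilane | COc1cc(C#C)ccc1O[Si](C(C)C)(C(C)C)C(C)C
F4 | step 11 | 2-methoxy-6-{[3-methoxy-4-(triisopropylsilyloxy)phenyl]ethynyl}-4-[3-(tert-butyldimethylsilyloxy)propyl]phenol | COc1cc(CCCO[Si](C)(C)C(C)(C)C)cc(C#Cc2ccc(O[Si](C(C)C)(C(C)C)C(C)C)c(OC)c2)c1O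
F5 | step 12 | methyl 7-methoxy-2-[3-methoxy-4-(triisopropylsilyloxy)phenyl]-3-(phenylselanyl)-5-[3-(tert-butyldimethylsilyloxy)propyl]-2,3-dihydrobenzofuran-3-carboxylate (racemic; selenium trans to the C2 aryl group; one enantiomer drawn) | COC(=O)[C@@]1([Se]c2ccccc2)[C@@H](c2ccc(O[Si](C(C)C)(C(C)C)C(C)C)c(OC)c2)Oc2c(OC)cc(CCCO[Si](C)(C)C(C)(C)C)cc21
F6 | step 6 | 4-(bromomethyl)-2-methoxy-1-(triisopropylsilyloxy)benzene | COc1cc(CBr)ccc1O[Si](C(C)C)(C(C)C)C(C)C
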